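**Retrosynthetic overview**

1. Target 29 ⇐ primary alcohol 26 ⇐ benzyl ether bis-angelate 25 ⇐ diol 23 (angelates put on last, in two stages) ⇐ tricyclic enedione 19, by oxygenation of the seven-membered ring (C7 ketone → C8=C9 enone → C9–OH → anti C7–OH).
2. 19 ⇐ cyclobutanone 17 (key step): the 3-methoxy-3-methylcyclobutanone opens to an enolate/oxocarbenium 1,4-zwitterion that adds across the C4=C10 ring alkene. The four-membered ketone ring (C11, C1, C2, C3) takes in C4 and C5 and becomes the cyclohexenone (C1–C5, C11), while the C11–C10 bond closes the cyclobutane (C4, C5, C11, C10).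
3. Enabling feature: the β-methyl enone C1(=O)–C2H=C3(CH3) is the retron of a 3-alkoxy-3-methylcyclobutanone, and the methyl-bearing quaternary C10 sits at the tertiary end of a trisubstituted C4=C10 alkene, one atom (C5) away from C11.
4. 17 ⇐ acid 13 + 2-methoxypropene (ketene [2+2]); cycloheptenone 11 ⇐ ring-closing metathesis of 10; the C5/C6 stereocentres ⇐ Ireland–Claisen rearrangement of ester 6, with chirality from the (R)-allylic alcohol 4.
5. Ring order: seven-membered ring (step 6) → auxiliary four-membered ketone (step 9) → six-membered enone ring and cyclobutane together (step 10).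

Key step: step 10

Remark on numbering: atom numbers in the text are longipinane numbers. C1 is the ring C=O, C2=C3 the enone (CH3 on C3), C4 and C11 the bridgeheads, C5 the CH bridge, C6 the quaternary carbon with CH3 and CH2O, C7 and C9 the oxygenated CH groups, C8 the CH2 between them, C10 the quaternary bridge carbon with CH3.

Remark on 5: racemic 5 is assumed to be purchasable and is used as such, because its stereocentre becomes the trigonal enolate carbon in step 4; ester 6 is therefore an epimer pair.

Remark on 24: angelic anhydride is assumed to be purchasable; each molecule transfers one angeloyl group and leaves the other as angelic acid.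

**Route**

Step 1
Reactants: 1 4-(tert-butyldimethylsilyloxy)but-1-yne; 2 acetaldehyde
Product: 3 (R)-6-(tert-butyldimethylsilyloxy)hex-3-yn-2-ol
Conditions: Me2Zn, ProPhenol ligand (enantiomer giving the R alcohol, 10 mol%), Ph3P=O (20 mol%), PhMe, 0 °C
Reagents that add atoms: none
Why: Zn–ProPhenol-catalysed asymmetric alkynylation of acetaldehyde (alkynylzinc addition), in which the chiral dinuclear zinc catalyst sets the (R)-carbinol centre that later controls C5 and C6.

Step 2
Reactants: 3 (R)-6-(tert-butyldimethylsilyloxy)hex-3-yn-2-ol
Product: 4 (2R,3Z)-6-(tert-butyldimethylsilyloxy)hex-3-en-2-ol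
Conditions: H2 (1 atm), Lindlar catalyst, quinoline, EtOAc, rt
Reagents that add atoms: none
Why: Lindlar semihydrogenation stops at the cis-alkene, and the Z geometry is what the chelated-enolate Claisen chair in step 4 needs for the required relative configuration.

Step 3
Reactants: 4 (2R,3Z)-6-(tert-butyldimethylsilyloxy)hex-3-en-2-ol; 5 (±)-3-(benzyloxy)-2-methylpropanoic acid
Product: 6 (2R,3Z)-6-(tert-butyldimethylsilyloxy)hex-3-en-2-yl 3-(benzyloxy)-2-methylpropanoate (epimer pair at the ester α-carbon)
Conditions: DCC, DMAP (cat.), CH2Cl2, 0 °C → rt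
Reagents that add atoms: none
Why: Steglich esterification of the secondary allylic alcohol leaves the carbinol centre untouched, and the α-stereocentre of 5 is irrelevant because it is enolised in step 4.

Step 4
Reactants: 6 allylic ester (epimer pair)
Product: 9 (2S,3R,4E)-2-[(benzyloxy)methyl]-3-[2-(tert-butyldimethylsilyloxy)ethyl]-2-methylhex-4-enoic acid, via silyl ketene acetal 7 (not isolated), via trimethylsilyl ester 8 (not isolated)
Conditions: LDA, THF, −78 °C; TMSCl/Et3N, −78 °C → rt, then 50 °C; aq. citric acid work-up
Reagents that add atoms: none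
Why: Ireland–Claisen rearrangement in which Li chelation by the β-benzyloxy oxygen fixes the tetrasubstituted enolate geometry (CH2OBn cis to OSi), and the chair with the carbinol methyl equatorial and the Z-substituent axial transfers the (R)-carbinol chirality to the quaternary C6 and the adjacent C5 (CH2OBn and the C5 arm cis in the later ring) and gives the E-propenyl group.

Step 5
Reactants: 9 Claisen acid
Product: 10 6-[(benzyloxy)methyl]-7-[2-(tert-butyldimethylsilyloxy)ethyl]-2,6-dimethyldeca-1,8-dien-5-one (configuration of 9 retained; 8E)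
Conditions: (3-methylbut-3-en-1-yl)lithium (2.5 equiv, from 4-bromo-2-methylbut-1-ene and t-BuLi), THF/Et2O, −78 → 0 °C; aq. NH4Cl
Reagents that add atoms: (3-methylbut-3-en-1-yl)lithium [Li]CCC(C)=C
Why: Ketone synthesis from a lithium carboxylate and an alkyllithium, in which the dilithio gem-diolate survives until work-up and the α-quaternary centre excludes enolisation, so no over-addition should occur.

Step 6
Reactants: 10 dienone
Product: 11 2-[(benzyloxy)methyl]-3-[2-(tert-butyldimethylsilyloxy)ethyl]-2,5-dimethylcyclohept-4-en-1-one (CH2OBn and the C3 side chain cis)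
Conditions: Grubbs II (5 mol%), CH2Cl2, 40 °C
Reagents that add atoms: none
Why: Ring-closing metathesis to the trisubstituted cycloheptene, favoured by the gem-disubstituted carbon in the chain and driven by loss of propene, with the alkene geometry fixed by the ring.

Step 7
Reactants: 11 silyl ether
Product: 12 2-[(benzyloxy)methyl]-3-(2-hydroxyethyl)-2,5-dimethylcyclohept-4-en-1-one
Conditions: HF·pyridine, THF/pyridine, 0 °C → rt
Reagents that add atoms: none
Why: Fluoride cleavage of the primary TBS ether, to which the benzyl ether, the ketone and the trisubstituted alkene are inert.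

Step 8
Reactants: 12 primary alcohol
Product: 13 {7-[(benzyloxy)methyl]-3,7-dimethyl-6-oxocyclohept-2-en-1-yl}acetic acid
Conditions: TEMPO (cat.), PhI(OAc)2 (2.2 equiv), MeCN/H2O, rt
Reagents that add atoms: water O
Why: TEMPO/PhI(OAc)2 oxidation in aqueous acetonitrile takes the primary alcohol through the aldehyde hydrate to the acid without touching the alkene or the benzyl ether.

Step 9
Reactants: 13 cycloheptenylacetic acid; 14 2-methoxypropene
Product: 17 2-{7-[(benzyloxy)methyl]-3,7-dimethyl-6-oxocyclohept-2-en-1-yl}-3-methoxy-3-methylcyclobutan-1-one (mixture of cyclobutanone diastereomers), via acid chloride 15 (not isolated), via ketene 16 (not isolated)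
Conditions: (COCl)2, DMF (cat.), CH2Cl2, 0 °C → rt; concentrate; then 14 (10 equiv), Et3N, MeCN, 60 °C, slow addition
Reagents that add atoms: none
Why: Dehydrochlorination of the acid chloride to the aldoketene and thermal ketene–enol ether [2+2] cycloaddition, in which the ketene carbonyl carbon bonds to the CH2 terminus so that the methoxy-bearing carbon ends β to the ketone; the two new ring stereocentres need no control because both become trigonal in step 10.

Step 10
Reactants: 17 cyclobutanone (diastereomer mixture)
Product: 19 14-O-benzyl longipin-2-ene-1,7-dione (tricyclic enedione; C6 bears CH3 and CH2OBn; ring system and configuration of 29), via methoxy ketone 18 (not isolated)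
Conditions: SnCl4 (2.5 equiv), CH2Cl2, −78 → −45 °C; then DBU, −45 °C → rt
Reagents that add atoms: none
Why: Proposed new method: SnCl4 binds the cyclobutanone carbonyl and the donor–acceptor four-membered ring opens between its α-carbon and the methoxy-bearing carbon to a tin enolate/methoxycarbenium 1,4-zwitterion, in which both former ring stereocentres are trigonal, so all diastereomers of 17 converge; the trisubstituted ring alkene then attacks the oxocarbenium through its CH terminus C4 (Markovnikov, 6-exo Prins closure through a chair), the tertiary cation left at C10 is captured by the enolate carbon C11 (4-exo C-alkylation, which closes the cyclobutane), and DBU removes methanol to give the enone. The closest known reactions are the Lewis-acid formal [4+2] cycloadditions of 3-alkoxycyclobutanones with allylsilanes and silyl enol ethers and the Lewis-acid stepwise [2+2] cycloadditions of unactivated alkenes with acrylates, in which a tertiary cation/metal enolate pair collapses to a cyclobutane; the terpinyl-to-pinyl cyclisation is the biosynthetic analogue. The four-membered ketone ring (C11, C1, C2, C3) thereby becomes the six-membered enone ring by taking in C4 and C5. The three new stereocentres (C4, C10, C11) are fixed by the existing C5 centre, because the short tether can deliver both bonds only to the alkene face that carries the side chain, and a trans ring fusion formed in a reversible Prins step cannot close and should revert. The step needs C–C bond formation at the less substituted alkene carbon (secured by the tertiary cation), enolate C-alkylation faster than proton loss, hydride shift or chloride capture (helped by ion-pair proximity, low temperature, the absence of oxygen at C9 and complexation of the C7 ketone by excess Lewis acid), and no O-alkylation (excluded by geometry, since it would give a bridgehead enol ether).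

Step 11
Reactants: 19 tricyclic enedione
Product: 20 14-O-benzyl longipina-2,8-diene-1,7-dione
Conditions: IBX (3 equiv), DMSO/PhF, 70 °C
Reagents that add atoms: none
Why: IBX dehydrogenation of the saturated ketone, where only C8 carries α-hydrogens (C6 is quaternary) and the existing enone cannot react further because its α′ and γ ring carbons are bridgeheads.

Step 12
Reactants: 20 dienedione
Product: 22 14-O-benzyl 9-hydroxylongipin-2-ene-1,7-dione (9-OH syn to CH2OBn), via pinacol boronate 21 (not isolated)
Conditions: CuCl (5 mol%), Josiphos-type ligand (6 mol%), NaOt-Bu (10 mol%), B2pin2 (1.1 equiv), MeOH (2 equiv), THF, rt; then NaBO3·4H2O, THF/H2O, rt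
Reagents that add atoms: sodium perborate O[B-]1(O)OO[B-](O)(O)OO1.[Na+].[Na+]
Why: Copper(I)-catalysed conjugate borylation followed by perborate oxidation with retention, in which the β-monosubstituted cycloheptenone should react much faster than the β,β-disubstituted enone and the chiral ligand–Cu–Bpin catalyst delivers boron to the C9 face syn to CH2OBn against a weak substrate bias.

Step 13
Reactants: 22 β-hydroxy ketone
Product: 23 14-O-benzyl 7,9-dihydroxylongipin-2-en-1-one (7,9-trans diol; 7-OH anti to CH2OBn)
Conditions: Me4NBH(OAc)3, MeCN/AcOH, −30 °C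
Reagents that add atoms: none
Why: Evans–Saksena reduction, in which the C9 alkoxy(acetoxy)borohydride delivers hydride intramolecularly to the C7 ketone to give the anti 1,3-diol, while the enone, which has no directing hydroxyl, is not reduced.

Step 14
Reactants: 23 benzyl ether diol; 24 angelic anhydride [(Z)-2-methylbut-2-enoic anhydride]
Product: 25 14-O-benzyl 7,9-bis(angeloyloxy)longipin-2-en-1-one
Conditions: LiHMDS (2.2 equiv), THF, −78 °C; then 24 (3 equiv), −78 → 0 °C; aq. NH4Cl
Reagents that add atoms: none
Why: Acyl transfer from angelic anhydride to the preformed dilithium dialkoxide, which needs no nucleophilic catalyst and runs at low temperature, so the two hindered secondary alcohols should be esterified with the Z geometry and all stereocentres intact, while the benzyl ether blocks the primary position and the enone has only bridgehead α′- and γ-ring hydrogens.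

Step 15
Reactants: 25 benzyl ether bis-angelate
Product: 26 7,9-bis(angeloyloxy)-14-hydroxylongipin-2-en-1-one
Conditions: BCl3, pentamethylbenzene, CH2Cl2, −78 → −40 °C; MeOH quench
Reagents that add atoms: none
Why: Lewis-acid debenzylation with pentamethylbenzene as benzyl-cation scavenger at low temperature, chosen because hydrogenolysis would reduce the enone and the angelates; an acyl shift from O7 to O14 would do no harm, since step 16 angeloylates whichever hydroxyl is free.

Step 16
Reactants: 26 primary alcohol; 27 angelic acid [(Z)-2-methylbut-2-enoic acid]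
Product: 29 CNP0266467.1 (tris-angelate target), via mixed anhydride 28 (not isolated)
Conditions: 27 (3 equiv), 2,4,6-trichlorobenzoyl chloride (3 equiv), Et3N, PhMe, rt; then 26, PhMe, 80 °C
Reagents that add atoms: none
Why: Yamaguchi-type acylation of the single remaining primary alcohol with the preformed angelic 2,4,6-trichlorobenzoic mixed anhydride without DMAP, in which the shielded trichlorobenzoyl carbonyl directs attack to the angeloyl carbonyl and the absence of a nucleophilic catalyst should keep angelate-to-tiglate isomerisation low; no stereocentre is touched.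

**Compound list**

1 | 4-(tert-butyldimethylsilyloxy)but-1-yne | C#CCCO[Si](C)(C)C(C)(C)C | starting material
2 | acetaldehyde | CC=O | starting material
3 | (R)-6-(tert-butyldimethylsilyloxy)hex-3-yn-2-ol | C[C@@H](O)C#CCCO[Si](C)(C)C(C)(C)C | intermediate
4 | (2R,3Z)-6-(tert-butyldimethylsilyloxy)hex-3-en-2-ol | C[C@@H](O)/C=C\CCO[Si](C)(C)C(C)(C)C | intermediate
5 | (±)-3-(benzyloxy)-2-methylpropanoic acid | CC(COCc1ccccc1)C(=O)O | starting material
6 | (2R,3Z)-6-(tert-butyldimethylsilyloxy)hex-3-en-2-yl 3-(benzyloxy)-2-methylpropanoate (epimer pair at the α-carbon) | C[C@@H](OC(=O)C(C)COCc1ccccc1)/C=C\CCO[Si](C)(C)C(C)(C)C | intermediate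
7 | silyl ketene acetal of 6 (CH2OBn cis to OSiMe3) | C[C@@H](O/C(O[Si](C)(C)C)=C(\C)COCc1ccccc1)/C=C\CCO[Si](C)(C)C(C)(C)C | intermediate
8 | trimethylsilyl ester of 9 | c1ccccc1COC[C@](C(=O)O[Si](C)(C)C)(C)[C@H](CCO[Si](C)(C)C(C)(C)C)/C=C/C | intermediate
9 | (2S,3R,4E)-2-[(benzyloxy)methyl]-3-[2-(tert-butyldimethylsilyloxy)ethyl]-2-methylhex-4-enoic acid | c1ccccc1COC[C@](C(=O)O)(C)[C@H](CCO[Si](C)(C)C(C)(C)C)/C=C/C | intermediate
10 | 6-[(benzyloxy)methyl]-7-[2-(tert-butyldimethylsilyloxy)ethyl]-2,6-dimethyldeca-1,8-dien-5-one (configuration of 9; 8E) | c1ccccc1COC[C@](C(=O)CCC(C)=C)(C)[C@H](CCO[Si](C)(C)C(C)(C)C)/C=C/C | intermediate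
11 | 2-[(benzyloxy)methyl]-3-[2-(tert-butyldimethylsilyloxy)ethyl]-2,5-dimethylcyclohept-4-en-1-one (CH2OBn and C3 side chain cis) | c1ccccc1COC[C@]1(C)[C@H](CCO[Si](C)(C)C(C)(C)C)C=C(C)CCC1=O | intermediate
12 | 2-[(benzyloxy)methyl]-3-(2-hydroxyethyl)-2,5-dimethylcyclohept-4-en-1-one | c1ccccc1COC[C@]1(C)[C@H](CCO)C=C(C)CCC1=O | intermediate
13 | {7-[(benzyloxy)methyl]-3,7-dimethyl-6-oxocyclohept-2-en-1-yl}acetic acid | c1ccccc1COC[C@]1(C)[C@H](CC(=O)O)C=C(C)CCC1=O | intermediate
14 | 2-methoxypropene | C=C(C)OC | starting material
15 | acid chloride of 13 | c1ccccc1COC[C@]1(C)[C@H](CC(=O)Cl)C=C(C)CCC1=O | intermediate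
16 | ketene from 15 | c1ccccc1COC[C@]1(C)[C@H](C=C=O)C=C(C)CCC1=O | intermediate
17 | 2-{7-[(benzyloxy)methyl]-3,7-dimethyl-6-oxocyclohept-2-en-1-yl}-3-methoxy-3-methylcyclobutan-1-one (cyclobutanone centres as mixture) | c1ccccc1COC[C@]1(C)[C@H](C2C(=O)CC2(C)OC)C=C(C)CCC1=O | intermediate
18 | 14-O-benzyl 3-methoxylongipinane-1,7-dione (C3 as mixture) | c1ccccc1COC[C@]1(C)[C@@H]2[C@H]3C(=O)CC(C)(OC)[C@@H]2[C@@]3(C)CCC1=O | intermediate
19 | 14-O-benzyl longipin-2-ene-1,7-dione | c1ccccc1COC[C@]1(C)[C@@H]2[C@H]3C(=O)C=C(C)[C@@H]2[C@@]3(C)CCC1=O | intermediate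
20 | 14-O-benzyl longipina-2,8-diene-1,7-dione | c1ccccc1COC[C@]1(C)[C@@H]2[C@H]3C(=O)C=C(C)[C@@H]2[C@@]3(C)C=CC1=O | intermediate
21 | C9 pinacol boronate of the 1,7-dione (boron syn to CH2OBn) | c1ccccc1COC[C@]1(C)[C@@H]2[C@H]3C(=O)C=C(C)[C@@H]2[C@@]3(C)[C@H](B4OC(C)(C)C(C)(C)O4)CC1=O | intermediate
22 | 14-O-benzyl 9-hydroxylongipin-2-ene-1,7-dione | c1ccccc1COC[C@]1(C)[C@@H]2[C@H]3C(=O)C=C(C)[C@@H]2[C@@]3(C)[C@H](O)CC1=O | intermediate
23 | 14-O-benzyl 7,9-dihydroxylongipin-2-en-1-one (7,9-trans) | c1ccccc1COC[C@]1(C)[C@@H]2[C@H]3C(=O)C=C(C)[C@@H]2[C@@]3(C)[C@H](O)C[C@H]1O | intermediate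
24 | angelic anhydride, (Z)-2-methylbut-2-enoic anhydride | C/C=C(/C)C(=O)OC(=O)/C(C)=C\C | starting material
25 | 14-O-benzyl 7,9-bis(angeloyloxy)longipin-2-en-1-one | c1ccccc1COC[C@]1(C)[C@@H]2[C@H]3C(=O)C=C(C)[C@@H]2[C@@]3(C)[C@H](OC(=O)/C(C)=C\C)C[C@H]1OC(=O)/C(C)=C\C | intermediate
26 | 7,9-bis(angeloyloxy)-14-hydroxylongipin-2-en-1-one | OC[C@]1(C)[C@@H]2[C@H]3C(=O)C=C(C)[C@@H]2[C@@]3(C)[C@H](OC(=O)/C(C)=C\C)C[C@H]1OC(=O)/C(C)=C\C | intermediate
27 | angelic acid, (Z)-2-methylbut-2-enoic acid | C/C=C(/C)C(=O)O | starting material
28 | angelic 2,4,6-trichlorobenzoic anhydride | C/C=C(/C)C(=O)OC(=O)c1c(Cl)cc(Cl)cc1Cl | intermediate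
29 | CNP0266467.1, 7,9,14-tris(angeloyloxy)longipin-2-en-1-one | C/C=C(/C)C(=O)OC[C@]1(C)[C@@H]2[C@H]3C(=O)C=C(C)[C@@H]2[C@@]3(C)[C@H](OC(=O)/C(C)=C\C)C[C@H]1OC(=O)/C(C)=C\C | target

**Totals and risks**

Total step count: 16. Longest linear sequence: 16 steps (1 → 29); 5, 14, 24, 27 and the organolithium of step 5 enter as side inputs.

Steps most likely to fail:

1. Step 10 (Proposed new method). After the Prins closure the tertiary cation may be lost by proton transfer or chloride capture before the enolate closes the strained four-membered ring, so the cascade would stop at a cis-fused bicycle. The fallback separates the two bond formations and uses known reaction types. From 17, TiCl4 in CH2Cl2 (−78 → 0 °C) should give ring opening, Prins cyclisation with chloride termination and loss of methanol, i.e. the cis-fused bicyclic chloro enone F1. Excess LDA/TMSCl then gives the bis(trimethylsilyl enol ether) F2, with the cross-conjugated dienol ether at the enone α′-carbon. AgOTf in CH2Cl2 at −78 °C ionises the tertiary chloride for an intramolecular Reetz-type α-tert-alkylation of the silyl enol ether, and aqueous work-up returns to the route at 19.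

2. Step 12. Boron delivery may show poor facial selectivity, because the substrate bias is weak and the catalyst may be mismatched, or the second enone may be borylated as well. The fallback brings the oxygen in as a nucleophile: from 20, Weitz–Scheffer epoxidation (t-BuOOH, DBU, CH2Cl2, 0 °C) of the less substituted cycloheptenone gives the epoxy ketone F3, and SmI2 in THF/MeOH at −90 °C opens the epoxide reductively at the α-carbon, returning to the route at 22.

3. Step 14. Acyl transfer to the two hindered alkoxides, each next to a quaternary carbon, may remain incomplete, and longer exposure to base may isomerise angelate to tiglate or deprotonate the enone methyl group. The fallback builds the Z-alkenes after acylation: from 23, esterification with 2-[bis(2,2,2-trifluoroethoxy)phosphoryl]propanoic acid (DCC, DMAP, CH2Cl2) gives the bis(phosphonopropionate) F4, and a twofold Still–Gennari olefination (KHMDS, 18-crown-6, THF, −78 °C) with acetaldehyde 2 forms the two (Z)-2-methylbut-2-enoates in place, returning to the route at 25.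

Further compounds
F1 | step 10 | cis-fused bicyclic chloro enone (tertiary chloride centre as mixture) | c1ccccc1COC[C@]1(C)[C@@H]2CC(=O)C=C(C)[C@@H]2C(C)(Cl)CCC1=O
F2 | step 10 | bis(trimethylsilyl enol ether) of F1 | c1ccccc1COC[C@]1(C)[C@@H]2C=C(O[Si](C)(C)C)C=C(C)[C@@H]2C(C)(Cl)CC=C1O[Si](C)(C)C
F3 | step 12 | 8,9-epoxy ketone of 20 (epoxide syn to CH2OBn) | c1ccccc1COC[C@]1(C)[C@@H]2[C@H]3C(=O)C=C(C)[C@@H]2[C@@]3(C)[C@@H]4O[C@@H]4C1=O
F4 | step 14 | bis{2-[bis(2,2,2-trifluoroethoxy)phosphoryl]propanoate} of 23 (phosphonate α-centres as mixture) | c1ccccc1COC[C@]1(C)[C@@H]2[C@H]3C(=O)C=C(C)[C@@H]2[C@@]3(C)[C@H](OC(=O)C(C)P(=O)(OCC(F)(F)F)OCC(F)(F)F)C[C@H]1OC(=O)C(C)P(=O)(OCC(F)(F)F)OCC(F)(F)F
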